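In a closed, stirred vessel of constant volume, free catalyst works through substrate and partner to give product. Two flasks are to be compared.

| flask | substrate | partner | free catalyst | temperature | remark | time |
|---|---|---|---|---|---|---|
| west | 20 mM | 24 mM | 1.4 mM | 10 °C | run made earlier |  |
| north-west | 20 mM | 24 mM | 2.3 mM | 21 °C | run made earlier |  |
| midnight | 20 mM | 24.0 mM | 1.0 mM |  | at 25 °C until 1.0 min, from then on at 5 °C | 2.0 min |
| spring | 20 mM | 24.0 mM | 2.0 mM |  | at 5 °C throughout | 2.0 min |

west run (percent of the substrate charged)

| time / min | product / % | substrate / % |
|---|---|---|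
| 0.500 | 8 | 88 |
| 1.00 | 17 | 85 |
| 2.00 | 32 | 64 |
| 3.00 | 52 | 45 |

north-west run (percent of the substrate charged)

| time / s | product / % | substrate / % |
|---|---|---|
| 10.0 | 10 | 86 |
| 12.0 | 14 | 84 |
| 25.0 | 32 | 72 |
| 40.0 | 44 | 54 |
| 80.0 | 81 | 21 |

(each reading ± 2 percentage points)

- the winner by amount of product, in percent of the substrate charged; "neither" if no more than 2 percentage points parts them (midnight / spring / neither)
- how much product is there at the end, in percent of the substrate charged: midnight
- how much product is there at the end, in percent of the substrate charged: spring



Both earlier runs climb roughly straight, and north-west is still climbing at 81 %. So we begin with one process, a catalyst turning over at a steady pace, and we name that pace the turnover frequency f: substrate converted per catalyst per unit time. Read from the last points, as readings with their scatter of 2 percentage points, it is 2.48 min⁻¹ in west and 5.28 min⁻¹ in north-west. These runs changed catalyst and temperature together, so we suppose that f depends on temperature and not on the amount of catalyst.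

The reckoning is

product fraction = f × [free catalyst] × time / [substrate]

With west's f throughout, midnight gets 24.8 % and spring 49.5 %, so spring leads.

Now add temperature. Carrying the ratio of the two readings on as an exponential in temperature gives the turnover frequency at the hot setting, 6.96 min⁻¹, and at the cold setting 1.75 min⁻¹. Both lie outside the measured range. Then

midnight: 43.6 %

spring: 35.1 %

The order swaps, and midnight leads.

Last comes the charge. Substrate is the limiting reagent, and in our reckoning control passes to it from the catalyst at the crossing time [substrate]/(f [free catalyst]). That is 2.87 min for midnight's hot stretch, which ends sooner, and 5.70 min for spring, beyond its end. So our numbers stand.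

The forecast names midnight, with 44 % (36 % to 53 %) for midnight and 33 % (25 % to 42 %) for spring, where our own reckoning gives 35.1 %. It adds: “The assumed catalyst order is the main uncertainty.”

The flask gives 50.0 % for midnight and 30.3 % for spring. The winner by amount of product is midnight. Midnight held 42.8 % of product at the change of temperature, after 1.00 min, and the cold stretch added 7.2 points. Our f at the hot setting had put 34.8 % on the hot stretch.

    partner + free catalyst → catalyst intermediate A (k = 145 L mol⁻¹ s⁻¹, Ea = 48.0 kJ mol⁻¹)
    catalyst intermediate A → catalyst intermediate B (k = 0.800 s⁻¹, Ea = 68.0 kJ mol⁻¹)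
    catalyst intermediate B ⇌ released group + catalyst intermediate C (K = 0.130 M, k = 5.56 s⁻¹, Ea = 57.0 kJ mol⁻¹, ΔH = −79.0 kJ mol⁻¹)
    substrate + catalyst intermediate C ⇌ catalyst intermediate D (K = 100 L mol⁻¹, k = 35.3 L mol⁻¹ s⁻¹, Ea = 52.0 kJ mol⁻¹, ΔH = −56.0 kJ mol⁻¹)
    catalyst intermediate D → catalyst intermediate E (k = 0.867 s⁻¹, Ea = 70.0 kJ mol⁻¹)
    catalyst intermediate E → free catalyst + product (k = 0.947 s⁻¹, Ea = 61.0 kJ mol⁻¹)
    (constants at 25 °C)

For a neighbour, midnight's flask with 1.7 mM of free catalyst, the same two values of f give 74.1 %. The flask gives 74.0 %.

All runs stem from a simulated flask with constants of no real substance, and the scatter is random.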